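# Proposal: 6β-[(2E,4E,6E)-Octa-2,4,6-trienoyloxy]-8β,9β-drimane-11,12-dioic acid (CNP0462207.1) by acyl-radical closure of ring B

Drimane numbering is used for every intermediate, including the monocyclic ones: ring A is C1–C5 and C10, ring B is C5–C10, C11 is the carboxyl on C9, C12 the carboxyl on C8, and β is the face of the C10 methyl.

## The problem

Target 21 is a trans-fused drimane with five stereocentres, and ring B carries three axial β groups on alternate carbons: the C10 methyl, the C12 carboxyl on C8 and the ester oxygen on C6. The quaternary C10 is the centre from which the others can be read, because its methyl and the 4β-methyl close the β face of ring B, so reagents reach C5, C6 and C8 from the α face. The equatorial C11 carboxyl at C9 and the trans fusion at C5 are the stable arrangements, whereas the axial C12 carboxyl at C8 is the less stable epimer and must be set kinetically and then kept away from base. O6 and C12 are syn-diaxial and close to a five-membered lactone whenever a free 6β-alkoxide sits next to an unhindered C12 ester. The O6 acyl group is a (2E,4E,6E)-trienoate that tolerates neither hydroxide, soft nucleophiles nor reduction, so it must come late, onto a very hindered axial alcohol, and the final deprotection can be neither hydrolytic nor reductive. The enabling feature is the 1,4 relation between oxygenated C6 and C12: with C12 as the ester of an acrylate on C8, C7 is the β-carbon of that acrylate, so the ring B bond C6–C7 joins two acceptor carbons. This calls for an acyl radical at C6, which also delivers C6 as a ketone.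

## Retrosynthesis

**21 ⇒ 20 (O–C bonds of two ester groups).** The carboxyls are masked as tert-butyl esters. Their cleavage by acid is alkyl–oxygen fission, which ignores the hindrance at C11 (next to C10) and at axial C12 and uses no base, nucleophile or reductant. Allyl esters removable with Pd(PPh3)4 (zerovalent palladium) were the other candidate. An unhindered C12 ester is expected to lactonise with the 6β-alkoxide on ketone reduction, and the lactone would then have to be opened and re-esterified to a hydroxy ester that can close again during acylation. The tert-butyl ester avoids this and saves two steps.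

**20 ⇒ 17 + 18 (acyl C–O bond at O6).** The trienoyl group is taken from the purchased acid 18, whose three E double bonds are already in place. Cutting here rather than building the triene on the substrate keeps the polyene out of all earlier chemistry. The forward reaction must acylate an axial alcohol flanked by three syn-axial groups.

**17 ⇒ 16 (C6–H bond).** The 6β-alcohol is traced to the 6-ketone 16. Hydride can only arrive on the α face, which gives the axial alcohol. The ketone is the oxidation level at which the key step delivers C6.

**16 ⇒ 15 (C6–C7 bond, ring B).** This is the central cut. A polar closure at C6–C7 is not available because C6 is a carbonyl carbon and C7 a Michael terminus. Cuts at C9–C10 or C5–C10 would leave ring B to be closed at a quaternary centre. The acyl radical from selenoester 15 is nucleophilic, adds to the unsubstituted terminus C7 of the electron-poor acrylate, and is indifferent to the crowding at C5. The precursor is monocyclic with only C5, C9 and C10 as stereocentres. The forward step must close 6-endo and take up hydrogen at C8 on the α face.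

**15 ⇒ 13 ⇒ 12 (C6–Se and C6–O bonds).** The selenoester comes from acid 13 and that from aldehyde 12. Nothing is simplified structurally, but the aldehyde is what the masked carbonyl of the next cut releases.

**12 ⇒ 10 (C5–H bond, C6 carbonyl oxygen).** The formyl group with its C5 hydrogen is traced to the vinylsilane C5=C6–Si of 10, by way of its epoxide 11. A vinylsilane is a masked aldehyde that can be unmasked with peracid and acid in the presence of the acrylate. Hydroboration of a plain exocyclic methylene would not spare the acrylate. The forward step must protonate the enol at C5 on the α face.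

**10 ⇒ 9 ⇒ 6 (ester O–C bonds, then the C9–C10 bond).** After removal of the tert-butyl groups, diacid 9 is the product of an Ireland–Claisen rearrangement of half ester 6 through ketene acetal 7 and silyl ester 8. The bond cut, C9–C10, makes the quaternary centre and its tertiary neighbour together. It converts the carbinol stereocentre at C6 into C10 and leaves the vinylsilane needed above. The alternative of alkylating a preformed ring at C10 would give no control of absolute configuration. The forward reaction requires the ketene acetal geometry with C8 cis to the alkoxy oxygen and a chair transition state.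

**6 ⇒ 4 + 5 (ester C–O bond).** Half ester 6 is the alcoholysis product of itaconic anhydride 5 with carbinol 4. The anhydride supplies C7, C8, C9, C11 and C12 in one piece with the methylene already in place, and its two carbonyls differ enough for regioselective opening.

**4 ⇒ 3 ⇒ 2 ⇒ 1 (C6–H, then C6–Si).** The single stereocentre of 4 comes from reagent-controlled reduction of acylsilane 3. The silicon is attached by adding a silyllithium reagent to β-cyclocitral 1, giving racemic carbinol 2, which is oxidised to 3. Compound 1 already contains ring A, the gem-dimethyl group, the C10 methyl and C6.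

## Roads not taken

**Alternative 1:** Cut C4–C5 and C9–C10 and make both rings from the acyclic β-keto ester A1. In the forward step a chiral Lewis acid-assisted Brønsted acid protonates the terminal olefin at C3, the chain folds chair–chair and the enol carbon C9 ends the cascade, giving methyl 8-oxodriman-11-oate A2.
- Merits: two rings and three stereocentres (C5, C9, C10) arise in one step from an achiral chain only two steps from bulk chemicals, with absolute configuration from a recoverable ligand. For the carbon skeleton this is clearly shorter than the present route.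
- Weak points: A2 has oxygen only at C8. C12 is missing and would have to be attached to C8 as the less stable axial carboxyl. C6 is an unfunctionalised methylene; oxygen there would need dehydrogenation to the C6–C7 enone and conjugate delivery of oxygen to the β face, which two axial methyls block. Protonative cyclisations ending on a β-keto ester also tend to need stoichiometric acid and to stop partly at monocyclic products.
- Comparison: it is better at ring construction and at C5, C9 and C10. The chosen plan sets against this that the C6 oxidation level and C12 both arrive in the bond-forming step that closes ring B.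

**Alternative 2:** Cut only C8–C12. In the forward step a tin hydride chain converts the bromomethylsilyl ether A3 on the 6β-oxygen into a silylmethyl radical that adds 6-exo to C8 of the C8=C9 unsaturated ester, giving the cyclic silyl ether A4.
- Merits: the configuration at C8 is fixed by the tether from O6 and is cis by construction. This is more secure than the intermolecular hydrogen transfer used here.
- Weak points: no skeletal ring is formed, so the complete 6β-hydroxylated bicyclic enoate must already exist as one enantiomer, and no short route to it is apparent. C12 arrives as a silylmethyl group, so a Tamao oxidation and two further oxidations of a primary alcohol are needed beside the liberated 6β-hydroxyl, which will lactonise. C9 still depends on a hydrogen transfer.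
- Comparison: it is better for C8. The chosen plan sets against this that one step closes ring B and sets C6 and C12 at useful oxidation levels, in fewer steps overall.

**Alternative 3:** Cut C9–C10 and close ring B by contraction of the cis-disubstituted lactone A5. After enolisation and O-silylation, A5 rearranges [3,3] through the tetrasubstituted C5=C10 olefin to give acid A6.
- Merits: it uses the same C6-to-C10 chirality transfer as step 5 here, but the enolate geometry is fixed by the lactone ring and C8 is already a stereocentre. In that respect it is better than the acyclic ketene acetal 7, whose geometry depends on the base.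
- Weak points: the C6–O bond is lost in the rearrangement. A6 has a C5=C6 olefin and no oxygen at C6; hydroboration would return it as the equatorial 6α-alcohol, so an oxidation–reduction pair follows. C12 is still an alcohol. The C9 carboxyl is α and must be epimerised next to the base-sensitive C8 centre.
- Comparison: geometric control is better there. The chosen plan sets against this that C6 stays a carbonyl carbon throughout and that C9, C11 and C12 have their final configuration and oxidation level before ring B closes, at the price of the kinetic hydrogen transfer at C8.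

Key step: step 10

Assumption: (−)-Ipc2BCl reduces acylsilane 3 to the R carbinol 4, silicon acting as the large group as in simpler acylsilanes; if MTPA ester analysis shows the opposite sense, (+)-Ipc2BCl is used and nothing else changes.

## Route

Step 1
Reactants: 1 β-cyclocitral
Product: 2 rac-[dimethyl(phenyl)silyl](2,6,6-trimethylcyclohex-1-en-1-yl)methanol
Conditions: PhMe2SiCl, Li, THF, 0 °C (gives PhMe2SiLi); then 1, THF, −78 °C; AcOH, −78 °C
Reagents that add atoms: chlorodimethyl(phenyl)silane, C[Si](C)(Cl)c1ccccc1 (used as dimethyl(phenyl)silyllithium, [Li][Si](C)(C)c1ccccc1)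
Why: Silyllithium reagents add 1,2 to aldehydes to give α-hydroxysilanes; the β-carbon of 1 is fully substituted, and the cold quench keeps the lithium alkoxide from Brook rearrangement.

Step 2
Reactants: 2 rac-[dimethyl(phenyl)silyl](2,6,6-trimethylcyclohex-1-en-1-yl)methanol
Product: 3 [dimethyl(phenyl)silyl](2,6,6-trimethylcyclohex-1-en-1-yl)methanone
Conditions: (COCl)2, DMSO, CH2Cl2, −78 °C; Et3N, −78 → 0 °C
Reagents that add atoms: none
Why: Swern oxidation of α-hydroxysilanes is the standard entry to acylsilanes and avoids the acid and heat that would ionise this allylic alcohol.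

Step 3
Reactants: 3 [dimethyl(phenyl)silyl](2,6,6-trimethylcyclohex-1-en-1-yl)methanone
Product: 4 (R)-[dimethyl(phenyl)silyl](2,6,6-trimethylcyclohex-1-en-1-yl)methanol
Conditions: (−)-Ipc2BCl, THF, −25 °C → rt; CH3CHO; aq. NaOH
Reagents that add atoms: none
Why: Reduction of acylsilanes with (−)-B-chlorodiisopinocampheylborane is a known route to enantioenriched α-silyl carbinols; with silicon as the large group the hydride should be delivered to give R at C6, and the acetaldehyde work-up frees the product from boron.

Step 4
Reactants: 4 (R)-[dimethyl(phenyl)silyl](2,6,6-trimethylcyclohex-1-en-1-yl)methanol; 5 itaconic anhydride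
Product: 6 4-{(R)-[dimethyl(phenyl)silyl](2,6,6-trimethylcyclohex-1-en-1-yl)methoxy}-2-methylidene-4-oxobutanoic acid
Conditions: 5 (3 equiv), PhMe, 90 °C, no base
Reagents that add atoms: none
Why: Alcoholysis of itaconic anhydride occurs at the non-conjugated carbonyl, which puts the carbinol on the CH2–CO side and leaves the acrylic acid free; amine bases are left out because they isomerise the anhydride to citraconic anhydride.

Step 5
Reactants: 6 4-{(R)-[dimethyl(phenyl)silyl](2,6,6-trimethylcyclohex-1-en-1-yl)methoxy}-2-methylidene-4-oxobutanoic acid
Product: 9 (2R)-2-[(1R,2E)-2-{[dimethyl(phenyl)silyl]methylidene}-1,3,3-trimethylcyclohexyl]-3-methylidenebutanedioic acid, via silyl ketene acetal 7 (not isolated), via bis(trimethylsilyl) ester 8 (not isolated)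
Conditions: LiN(i-Pr)2 (2.4 equiv), Me3SiCl (3 equiv), THF, −78 °C → rt, then 60 °C; 1 M HCl
Reagents that add atoms: none
Why: Ireland–Claisen rearrangement of an α-silyl allylic ester, a known route to E-vinylsilanes with chirality transfer: the acid is silylated in the flask and kinetic enolisation places C8 cis to the alkoxy oxygen. In the chair transition state the C6 hydrogen, not silicon, faces the C10 methyl (A1,3 strain), so the R carbinol sends C9 to the face of C10 required for 21, and the ketene acetal geometry sets C9 with C11 as required.

Step 6
Reactants: 9 (2R)-2-[(1R,2E)-2-{[dimethyl(phenyl)silyl]methylidene}-1,3,3-trimethylcyclohexyl]-3-methylidenebutanedioic acid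
Product: 10 di-tert-butyl (2R)-2-[(1R,2E)-2-{[dimethyl(phenyl)silyl]methylidene}-1,3,3-trimethylcyclohexyl]-3-methylidenebutanedioate
Conditions: t-BuOC(=NH)CCl3 (4 equiv), CH2Cl2–cyclohexane, rt
Reagents that add atoms: tert-butyl 2,2,2-trichloroacetimidate, CC(C)(C)OC(=N)C(Cl)(Cl)Cl
Why: Carboxylic acids are O-alkylated by the trichloroacetimidate without added acid; the new bond is O–C(CH3)3, so the hindrance of the C11 acid does not matter, and vinylsilane and acrylate are left alone.

Step 7
Reactants: 10 di-tert-butyl (2R)-2-[(1R,2E)-2-{[dimethyl(phenyl)silyl]methylidene}-1,3,3-trimethylcyclohexyl]-3-methylidenebutanedioate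
Product: 12 di-tert-butyl (2R)-2-[(1S,2S)-2-formyl-1,3,3-trimethylcyclohexyl]-3-methylidenebutanedioate, via epoxysilane 11 (not isolated)
Conditions: mCPBA, NaHCO3, CH2Cl2, 0 °C; then 1 M aq. H2SO4, THF, 0 °C
Reagents that add atoms: 3-chloroperbenzoic acid, O=C(OO)c1cccc(Cl)c1 (its oxygen stays on C6 when the epoxide opens at the tertiary C5)
Why: The peracid epoxidises the electron-rich vinylsilane and not the acrylate; acid opens the α,β-epoxysilane and loss of the silanol (Peterson-type elimination, the masked-carbonyl chemistry of epoxysilanes) gives the enol of the aldehyde. The enol should be protonated at C5 on the α face, away from the axial methyls on C4 and C10, which puts H5 trans to the C10 methyl; any C5 epimer is removed by chromatography.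

Step 8
Reactants: 12 di-tert-butyl (2R)-2-[(1S,2S)-2-formyl-1,3,3-trimethylcyclohexyl]-3-methylidenebutanedioate
Product: 13 (1S,2S)-2-[(2R)-1,4-di-tert-butoxy-3-methylidene-1,4-dioxobutan-2-yl]-2,6,6-trimethylcyclohexane-1-carboxylic acid
Conditions: NaClO2, NaH2PO4, 2-methylbut-2-ene, t-BuOH–H2O, rt
Reagents that add atoms: sodium chlorite, [Na+].[O-]Cl=O
Why: Pinnick oxidation converts hindered, epimerisable aldehydes to acids under buffered conditions and leaves the acrylate and the tert-butyl esters untouched.

Step 9
Reactants: 13 (1S,2S)-2-[(2R)-1,4-di-tert-butoxy-3-methylidene-1,4-dioxobutan-2-yl]-2,6,6-trimethylcyclohexane-1-carboxylic acid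
Product: 15 di-tert-butyl (3R)-2-methylidene-3-{(1R,2S)-1,3,3-trimethyl-2-[(phenylselanyl)carbonyl]cyclohexyl}butanedioate, via acid chloride 14 (not isolated)
Conditions: Me2C=C(Cl)NMe2, CH2Cl2, 0 °C → rt; then PhSeH (1.1 equiv), pyridine, −20 → 0 °C
Reagents that add atoms: benzeneselenol, [SeH]c1ccccc1
Why: The chloroenamine forms the acid chloride under neutral conditions that spare the tert-butyl esters, and acylation of the selenol by an acid chloride is the standard selenoester synthesis. Kept cold and near stoichiometric, the selenol should acylate faster than it adds to the hindered α-substituted tert-butyl acrylate.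

Step 10
Reactants: 15 di-tert-butyl (3R)-2-methylidene-3-{(1R,2S)-1,3,3-trimethyl-2-[(phenylselanyl)carbonyl]cyclohexyl}butanedioate
Product: 16 di-tert-butyl (1S,2S,4aS,8aS)-5,5,8a-trimethyl-4-oxodecahydronaphthalene-1,2-dicarboxylate (di-tert-butyl 6-oxo-8β,9β-drimane-11,12-dioate)
Conditions: Bu3SnH (1.3 equiv, syringe pump), AIBN (0.2 equiv), PhH (0.01 M), 80 °C
Reagents that add atoms: none
Why: The stannyl radical abstracts the phenylselanyl group and leaves a nucleophilic acyl radical at C6, which adds to C7, the unsubstituted terminus of the electron-poor acrylate, forming C6–C7. Ring B closes in the 6-endo mode, because 5-exo attack would have to occur at the fully substituted C8 and would give a primary radical, whereas 6-endo gives a tertiary α-ester radical. The closest known reaction type is the 6-endo cyclisation of selenoester-derived acyl radicals onto α-substituted acrylates. The one new stereocentre, C8, is set when the C8 radical takes hydrogen from Bu3SnH; the β face is shielded by the syn-axial C10 methyl and by the neighbouring 9β ester, so hydrogen should arrive on the α face and leave the C12 ester axial and cis to C11. The trans ring fusion and C9 are carried over from 15, in which C6 and C9 sit trans-diequatorial on ring A and are therefore close. The step needs cyclisation to outrun loss of CO and direct reduction of the acyl radical, which the slow addition of stannane and the preorganised chain serve. The tert-butyl esters offer the C8 radical no olefin to attack, which allyl esters would.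

Step 11
Reactants: 16 di-tert-butyl (1S,2S,4aS,8aS)-5,5,8a-trimethyl-4-oxodecahydronaphthalene-1,2-dicarboxylate
Product: 17 di-tert-butyl (1S,2S,4R,4aS,8aS)-4-hydroxy-5,5,8a-trimethyldecahydronaphthalene-1,2-dicarboxylate (6β-alcohol)
Conditions: NaBH4, MeOH, 0 °C → rt
Reagents that add atoms: none
Why: Borohydride can reach C6 only from the α face, since the β face carries three axial groups (4β-methyl, C10 methyl, C12 ester), so the axial 6β-alcohol should form; the tert-butyl ester at C12 is too hindered for the neighbouring alkoxide to close the lactone.

Step 12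
Reactants: 17 di-tert-butyl (1S,2S,4R,4aS,8aS)-4-hydroxy-5,5,8a-trimethyldecahydronaphthalene-1,2-dicarboxylate; 18 (2E,4E,6E)-octa-2,4,6-trienoic acid
Product: 20 di-tert-butyl (1S,2S,4R,4aS,8aS)-5,5,8a-trimethyl-4-{[(2E,4E,6E)-octa-2,4,6-trienoyl]oxy}decahydronaphthalene-1,2-dicarboxylate, via mixed anhydride 19 (not isolated)
Conditions: 18, 2,4,6-Cl3C6H2COCl, Et3N, THF, rt; then 17, DMAP, PhMe, rt → 60 °C
Reagents that add atoms: none
Why: Yamaguchi esterification through the mixed anhydride and the acylpyridinium ion is the usual method for hindered secondary alcohols and uses the trienoic acid directly with its geometry intact; with the tert-butyl ester at C12 no lactonisation can compete.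

Step 13
Reactants: 20 di-tert-butyl (1S,2S,4R,4aS,8aS)-5,5,8a-trimethyl-4-{[(2E,4E,6E)-octa-2,4,6-trienoyl]oxy}decahydronaphthalene-1,2-dicarboxylate
Product: 21 (1S,2S,4R,4aS,8aS)-5,5,8a-trimethyl-4-{[(2E,4E,6E)-octa-2,4,6-trienoyl]oxy}decahydronaphthalene-1,2-dicarboxylic acid (CNP0462207.1)
Conditions: CF3CO2H–CH2Cl2 1:4, 0 °C → rt
Reagents that add atoms: none
Why: tert-Butyl esters are cleaved by trifluoroacetic acid through alkyl–oxygen fission, which is indifferent to the hindrance at C11 and C12 and involves no base, nucleophile or reductant that could touch the trienoate or epimerise C8.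

## Compound list

1 | β-cyclocitral (2,6,6-trimethylcyclohex-1-ene-1-carbaldehyde) | CC1=C(C=O)C(C)(C)CCC1 | starting material
2 | rac-[dimethyl(phenyl)silyl](2,6,6-trimethylcyclohex-1-en-1-yl)methanol | CC1=C(C(O)[Si](C)(C)c2ccccc2)C(C)(C)CCC1 | intermediate
3 | [dimethyl(phenyl)silyl](2,6,6-trimethylcyclohex-1-en-1-yl)methanone | CC1=C(C(=O)[Si](C)(C)c2ccccc2)C(C)(C)CCC1 | intermediate
4 | (R)-[dimethyl(phenyl)silyl](2,6,6-trimethylcyclohex-1-en-1-yl)methanol | CC1=C([C@H](O)[Si](C)(C)c2ccccc2)C(C)(C)CCC1 | intermediate
5 | itaconic anhydride (3-methylideneoxolane-2,5-dione) | C=C1CC(=O)OC1=O | starting material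
6 | 4-{(R)-[dimethyl(phenyl)silyl](2,6,6-trimethylcyclohex-1-en-1-yl)methoxy}-2-methylidene-4-oxobutanoic acid | CC1=C([C@H](OC(=O)CC(=C)C(=O)O)[Si](C)(C)c2ccccc2)C(C)(C)CCC1 | intermediate
7 | trimethylsilyl (3E)-4-{(R)-[dimethyl(phenyl)silyl](2,6,6-trimethylcyclohex-1-en-1-yl)methoxy}-2-methylidene-4-[(trimethylsilyl)oxy]but-3-enoate | CC1=C([C@H](O/C(O[Si](C)(C)C)=C\C(=C)C(=O)O[Si](C)(C)C)[Si](C)(C)c2ccccc2)C(C)(C)CCC1 | intermediate (not isolated)
8 | bis(trimethylsilyl) (2R)-2-[(1R,2E)-2-{[dimethyl(phenyl)silyl]methylidene}-1,3,3-trimethylcyclohexyl]-3-methylidenebutanedioate | C[Si](C)(C)OC(=O)C(=C)[C@H](C(=O)O[Si](C)(C)C)[C@@]1(C)CCCC(C)(C)/C1=C\[Si](C)(C)c2ccccc2 | intermediate (not isolated)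
9 | (2R)-2-[(1R,2E)-2-{[dimethyl(phenyl)silyl]methylidene}-1,3,3-trimethylcyclohexyl]-3-methylidenebutanedioic acid | OC(=O)C(=C)[C@H](C(=O)O)[C@@]1(C)CCCC(C)(C)/C1=C\[Si](C)(C)c2ccccc2 | intermediate
10 | di-tert-butyl (2R)-2-[(1R,2E)-2-{[dimethyl(phenyl)silyl]methylidene}-1,3,3-trimethylcyclohexyl]-3-methylidenebutanedioate | CC(C)(C)OC(=O)C(=C)[C@H](C(=O)OC(C)(C)C)[C@@]1(C)CCCC(C)(C)/C1=C\[Si](C)(C)c2ccccc2 | intermediate
11 | di-tert-butyl (2R)-2-{2-[dimethyl(phenyl)silyl]-4,8,8-trimethyl-1-oxaspiro[2.5]octan-4-yl}-3-methylidenebutanedioate (C5–C6 epoxide of 10; C9 and C10 as in 10; epoxide face not fixed) | CC(C)(C)OC(=O)C(=C)[C@H](C(=O)OC(C)(C)C)[C@@]1(C)CCCC(C)(C)C12OC2[Si](C)(C)c1ccccc1 | intermediate (not isolated)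
12 | di-tert-butyl (2R)-2-[(1S,2S)-2-formyl-1,3,3-trimethylcyclohexyl]-3-methylidenebutanedioate | O=C[C@H]1C(C)(C)CCC[C@]1(C)[C@@H](C(=O)OC(C)(C)C)C(=C)C(=O)OC(C)(C)C | intermediate
13 | (1S,2S)-2-[(2R)-1,4-di-tert-butoxy-3-methylidene-1,4-dioxobutan-2-yl]-2,6,6-trimethylcyclohexane-1-carboxylic acid | OC(=O)[C@H]1C(C)(C)CCC[C@]1(C)[C@@H](C(=O)OC(C)(C)C)C(=C)C(=O)OC(C)(C)C | intermediate
14 | di-tert-butyl (2R)-2-[(1R,2S)-2-(chlorocarbonyl)-1,3,3-trimethylcyclohexyl]-3-methylidenebutanedioate | ClC(=O)[C@H]1C(C)(C)CCC[C@]1(C)[C@@H](C(=O)OC(C)(C)C)C(=C)C(=O)OC(C)(C)C | intermediate (not isolated)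
15 | di-tert-butyl (3R)-2-methylidene-3-{(1R,2S)-1,3,3-trimethyl-2-[(phenylselanyl)carbonyl]cyclohexyl}butanedioate | O=C([Se]c1ccccc1)[C@H]1C(C)(C)CCC[C@]1(C)[C@@H](C(=O)OC(C)(C)C)C(=C)C(=O)OC(C)(C)C | intermediate
16 | di-tert-butyl (1S,2S,4aS,8aS)-5,5,8a-trimethyl-4-oxodecahydronaphthalene-1,2-dicarboxylate | O=C1C[C@H](C(=O)OC(C)(C)C)[C@H](C(=O)OC(C)(C)C)[C@@]2(C)CCCC(C)(C)[C@H]12 | intermediate
17 | di-tert-butyl (1S,2S,4R,4aS,8aS)-4-hydroxy-5,5,8a-trimethyldecahydronaphthalene-1,2-dicarboxylate | O[C@@H]1C[C@H](C(=O)OC(C)(C)C)[C@H](C(=O)OC(C)(C)C)[C@@]2(C)CCCC(C)(C)[C@H]12 | intermediate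
18 | (2E,4E,6E)-octa-2,4,6-trienoic acid | C/C=C/C=C/C=C/C(=O)O | starting material
19 | (2E,4E,6E)-octa-2,4,6-trienoic 2,4,6-trichlorobenzoic anhydride | C/C=C/C=C/C=C/C(=O)OC(=O)c1c(Cl)cc(Cl)cc1Cl | intermediate (not isolated)
20 | di-tert-butyl (1S,2S,4R,4aS,8aS)-5,5,8a-trimethyl-4-{[(2E,4E,6E)-octa-2,4,6-trienoyl]oxy}decahydronaphthalene-1,2-dicarboxylate | C/C=C/C=C/C=C/C(=O)O[C@@H]1C[C@H](C(=O)OC(C)(C)C)[C@H](C(=O)OC(C)(C)C)[C@@]2(C)CCCC(C)(C)[C@H]12 | intermediate
21 | (1S,2S,4R,4aS,8aS)-5,5,8a-trimethyl-4-{[(2E,4E,6E)-octa-2,4,6-trienoyl]oxy}decahydronaphthalene-1,2-dicarboxylic acid | C/C=C/C=C/C=C/C(=O)O[C@@H]1C[C@H](C(=O)O)[C@H](C(=O)O)[C@@]2(C)CCCC(C)(C)[C@H]12 | target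

## Step count and the least certain steps

Total: 13 steps. Longest linear sequence: 13 steps (1 to 21); acid 18 is bought and activated within step 12.

**Step 10 (key step).** The acyl radical sits on a secondary carbon between two quaternary ones, so loss of CO and direct reduction to aldehyde 12 may compete with ring closure. Hydrogen transfer to the C8 radical may also be less α-selective than argued. Fallback: make the same bond by polar umpolung. An N-heterocyclic carbene (triazolium salt with Et3N) converts aldehyde 12 into its acyl-anion equivalent, which adds to C7 in an intramolecular Stetter reaction. This sets out from 12 and returns at 16; C8 is then set by protonation of the ester enolate, again from the open α face. No new compound is involved.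

**Step 3.** The ketone is flanked by a bulky trimethylcyclohexenyl group, so reduction may be slow and the sense or level of induction may differ from simple acylsilanes. Fallback: classical resolution. Racemic 2 is esterified with (S)-O-methylmandelic acid (DCC, DMAP), the diastereomers are separated, and the ester of the R carbinol, (R)-[dimethyl(phenyl)silyl](2,6,6-trimethylcyclohex-1-en-1-yl)methyl (2S)-2-methoxy-2-phenylacetate F1, is cleaved with i-Bu2AlH at −78 °C. This sets out from 2 and returns at 4.

**Step 5.** The ketene acetal is a silyloxydiene made next to a silyl acrylate, so amide addition to the acrylate and loss of geometric control (hence of C9) are the likely failures. The shift onto a tetrasubstituted olefin may also be slow enough for the ketene acetal to decay. Fallback: cap the acid and switch to soft enolisation.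
- Half ester 6 is converted with the trichloroacetimidate into the mixed diester 1-tert-butyl 4-{(R)-[dimethyl(phenyl)silyl](2,6,6-trimethylcyclohex-1-en-1-yl)methyl} 2-methylidenebutanedioate F2.
- (c-C6H11)2BOSO2CF3 and Et3N give the boron ketene acetal tert-butyl (3Z)-4-[(dicyclohexylboranyl)oxy]-4-{(R)-[dimethyl(phenyl)silyl](2,6,6-trimethylcyclohex-1-en-1-yl)methoxy}-2-methylidenebut-3-enoate F3, with C8 again cis to the alkoxy oxygen. Boron ketene acetals rearrange at or below room temperature.
- Aqueous work-up gives (2R)-3-(tert-butoxycarbonyl)-2-[(1R,2E)-2-{[dimethyl(phenyl)silyl]methylidene}-1,3,3-trimethylcyclohexyl]but-3-enoic acid F4, which the imidate converts into 10.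

This sets out from 6 and returns at 10.

**Step 7.** The configuration at C5 depends on the face of enol protonation. The equatorial formyl group of 12 lies between two quaternary carbons and is not clearly the more stable epimer, so prolonged acid contact would erode the ratio. Capture of a C5 cation by the C11 ester is a second possible leak. Fallback: equilibration and recycling instead of kinetic control. The C5 epimer di-tert-butyl (2R)-2-[(1S,2R)-2-formyl-1,3,3-trimethylcyclohexyl]-3-methylidenebutanedioate F5 is separated, equilibrated with DBU in toluene and chromatographed again. This sets out from the epimer mixture obtained from 10 and returns at 12.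

**Step 9.** The acid is extremely hindered, and free selenol is a good Michael donor, so slow acylation with competing addition of selenol to the acrylate is the risk. Fallback: omit the selenoester and generate the same acyl radical from the aldehyde. tert-Dodecanethiol with AIBN abstracts the formyl hydrogen of 12 (thiol-catalysed radical hydroacylation), and the chain closes ring B as in step 10. This sets out from 12 and returns at 16. No new compound is involved.

**Step 12.** The 6β-hydroxyl is axial and flanked by three syn-axial groups, so acylation by the bulky acylpyridinium ion may stall, and forcing conditions could isomerise the triene. Fallback: attach a small acyl group and build the triene on it. Alcohol 17 is esterified with diethylphosphonoacetic acid and DCC to give di-tert-butyl (1S,2S,4R,4aS,8aS)-4-{[2-(diethoxyphosphoryl)acetyl]oxy}-5,5,8a-trimethyldecahydronaphthalene-1,2-dicarboxylate F6. A Horner–Wadsworth–Emmons reaction with (2E,4E)-hexa-2,4-dienal (LiCl, DBU, MeCN) then forms the E C2=C3 bond. This sets out from 17 and returns at 20.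

## Further compounds

F0 | step 10 | none | none
F1 | step 3 | (R)-[dimethyl(phenyl)silyl](2,6,6-trimethylcyclohex-1-en-1-yl)methyl (2S)-2-methoxy-2-phenylacetate | CC1=C([C@H](OC(=O)[C@@H](OC)c2ccccc2)[Si](C)(C)c3ccccc3)C(C)(C)CCC1
F2 | step 5 | 1-tert-butyl 4-{(R)-[dimethyl(phenyl)silyl](2,6,6-trimethylcyclohex-1-en-1-yl)methyl} 2-methylidenebutanedioate | CC1=C([C@H](OC(=O)CC(=C)C(=O)OC(C)(C)C)[Si](C)(C)c2ccccc2)C(C)(C)CCC1
F3 | step 5 | tert-butyl (3Z)-4-[(dicyclohexylboranyl)oxy]-4-{(R)-[dimethyl(phenyl)silyl](2,6,6-trimethylcyclohex-1-en-1-yl)methoxy}-2-methylidenebut-3-enoate | CC1=C([C@H](O/C(OB(C2CCCCC2)C2CCCCC2)=C\C(=C)C(=O)OC(C)(C)C)[Si](C)(C)c3ccccc3)C(C)(C)CCC1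
F4 | step 5 | (2R)-3-(tert-butoxycarbonyl)-2-[(1R,2E)-2-{[dimethyl(phenyl)silyl]methylidene}-1,3,3-trimethylcyclohexyl]but-3-enoic acid | CC(C)(C)OC(=O)C(=C)[C@H](C(=O)O)[C@@]1(C)CCCC(C)(C)/C1=C\[Si](C)(C)c2ccccc2
F5 | step 7 | di-tert-butyl (2R)-2-[(1S,2R)-2-formyl-1,3,3-trimethylcyclohexyl]-3-methylidenebutanedioate | O=C[C@@H]1C(C)(C)CCC[C@]1(C)[C@@H](C(=O)OC(C)(C)C)C(=C)C(=O)OC(C)(C)C
F0 | step 9 | none | none
F6 | step 12 | di-tert-butyl (1S,2S,4R,4aS,8aS)-4-{[2-(diethoxyphosphoryl)acetyl]oxy}-5,5,8a-trimethyldecahydronaphthalene-1,2-dicarboxylate | CCOP(=O)(OCC)CC(=O)O[C@@H]1C[C@H](C(=O)OC(C)(C)C)[C@H](C(=O)OC(C)(C)C)[C@@]2(C)CCCC(C)(C)[C@H]12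
A1 | alternative 1 | methyl (6E)-7,11-dimethyl-3-oxododeca-6,10-dienoate | COC(=O)CC(=O)CC/C=C(\C)CCC=C(C)C
A2 | alternative 1 | methyl 8-oxodriman-11-oate (5α-H, 9β-ester, 10β-methyl) | C1CC(=O)[C@H](C(=O)OC)[C@@]2(C)CCCC(C)(C)[C@H]12
A3 | alternative 2 | 2-(trimethylsilyl)ethyl 6β-{[(bromomethyl)dimethylsilyl]oxy}drim-8-en-11-oate | BrC[Si](C)(C)O[C@@H]1CC=C(C(=O)OCC[Si](C)(C)C)[C@@]2(C)CCCC(C)(C)[C@H]12
A4 | alternative 2 | cyclic 6β-O,12-C dimethylsilylene derivative of 2-(trimethylsilyl)ethyl 8β,9β-driman-11-oate | O1[C@@H]2C[C@H](C[Si]1(C)C)[C@H](C(=O)OCC[Si](C)(C)C)[C@@]3(C)CCCC(C)(C)[C@H]23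
A5 | alternative 3 | (4S,6S)-4-{[tert-butyl(dimethyl)silyl]oxymethyl}-6-(2,6,6-trimethylcyclohex-1-en-1-yl)oxan-2-one | O=C1C[C@@H](CO[Si](C)(C)C(C)(C)C)C[C@H](O1)C2=C(C)CCCC2(C)C
A6 | alternative 3 | 12-(tert-butyldimethylsilyloxy)drim-5-en-11-oic acid (8β-C12, 9α-carboxyl, 10β-methyl) | C1=C2C(C)(C)CCC[C@]2(C)[C@H](C(=O)O)[C@@H](CO[Si](C)(C)C(C)(C)C)C1
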